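The data were computed with constants of no real substance.

A small charge of free catalyst, 18 mol% on the solid substrate, served both the red run and the flask, but doubling the solid substrate gave the flask twice the charged catalyst concentration.

- red: solid substrate 0.12 M; free catalyst 18 mol%; run made earlier
- flask: solid substrate 0.24 M; free catalyst 18 mol%; time 40 h

red run (percent of the solid substrate charged)

| time / h | target / % | isomer of the product A / % |
|---|---|---|
| 1.50 | 10.4 | 1.7 |
| 3.00 | 10.3 | 3.4 |
| 5.00 | 9.0 | 5.3 |
| 6.00 | 8.8 | 5.2 |
| 8.00 | 8.2 | 6.1 |
| 10.0 | 8.2 | 7.0 |
| 12.0 | 7.3 | 7.3 |

(readings scatter by 0.3 percentage points)

- given per volume of solution although it is solid: solid substrate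
- the earlier runs were read with a standard deviation of 0.3 percentage points
- at the start none of the solid substrate is in solution
- no earlier run changes the charge of free catalyst; that part of a forecast is a guess

* ratio of target to isomer of the product A at 40 min
* ratio of target to isomer of the product A at 40 h

I turned the question round: for target still to lead in the flask at 40 h, its crossing with the isomer of the product A would have to lie beyond that time. In the red run, the two read level at 12.0 h. I multiplied the charged catalyst concentration by that time and called the product the crossing dose, 933 M·s. This was a guess, since no earlier run varied the catalyst: I took the growth of the isomer of the product A as pseudo-first-order at a given catalyst concentration. The dose put the flask's crossing at 6.00 h, earlier than 40 h by a factor of 6.67, so I expected a ratio below one there. At 40 min, by this reckoning, the flask had the dose the red run had at 1.33 h, and the first red readings, at 1.50 h, read a ratio of 6.12, which I took.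

The forecast gave 8 and 0.9, reasoning that “this equilibrium should be reached regardless of concentration”.

The flask gave 3.81 and 0.450.

    starting material ⇌ target (K = 0.350, k = 0.00620 min⁻¹)
    starting material + free catalyst ⇌ isomer of the product A + free catalyst, rate k2*[starting material]*[free catalyst] forward; the back reaction follows from the equilibrium constant (K = 3.00, k = 0.0300 M⁻¹ min⁻¹)
    starting material + free catalyst ⇌ isomer of the product B + free catalyst, rate k3*[starting material]*[free catalyst] forward; the back reaction follows from the equilibrium constant (K = 1.50, k = 0.180 M⁻¹ min⁻¹)
    solid substrate ⇌ starting material, rate k4*(cs4 - [starting material]) while solid is left; crystals form when [starting material] > cs4 (solubility = 0.120 M, k = 0.0250 min⁻¹)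
    starting material ⇌ dormant form (K = 1.30, k = 0.0240 min⁻¹)
    starting material + free catalyst → spent catalyst (k = 0.0370 M⁻¹ min⁻¹)

In the flask, target and isomer of the product A stood equal at 6.43 h, close to my 6.00 h, while free catalyst had a half-life of 5.7 h by the step to spent catalyst at 0.970 h, shorter than 40 h, and 2.06% of its charge stood at 40.0 h. In a neighbouring flask with a quarter of the catalyst, the crossing dose gave 24.0 h, earlier than 40 h, yet at 40.0 h free catalyst stood at 0.214% of its charge and the ratio at 2.76.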